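The runs stem from a simulated flask with made-up constants; the scatter is artificial.

**Minutes of the meeting on the four flasks**

If an X can go forward to D and G or meet a second L and become E, the meeting held, the chance at that fork (the selectivity) is what a row of flasks has to be judged by.

| flask | L | Z | remark | time |
|---|---|---|---|---|
| amber | 0.30 M | 0.64 M | run made earlier |  |
| grey | 1.1 M | 0.64 M | run made earlier |  |
| south-west | 0.40 M | 0.640 M |  | 15 h |
| south-east | 0.80 M | 0.640 M |  | 15 h |
| north | 1.5 M | 0.640 M |  | 15 h |
| north-west | 3.0 M | 0.640 M |  | 15 h |

| amber: time / h | amber: D / % | grey: time / h | grey: D / % |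
|---|---|---|---|
| 1.00 | 2.6 | 0.833 | 0.8 |
| 2.50 | 7.6 | 1.50 | 4.2 |
| 5.00 | 14.0 | 3.00 | 5.7 |
| 8.00 | 19.3 | 6.00 | 11.7 |
| 10.0 | 25.4 | 10.0 | 15.3 |

(each reading ± 1 percentage point)

- in percentages every species weighs as the L in it: one E counts as two
- steps that have been proposed: L + Z <-> X; X <-> D + G; L + X -> E
- "hardly changes" means that all values lie within two and a half points (for a concentration: within two and a half percent of the largest)

* [D] at the end for south-west, south-east, north, north-west, in this order
* the course of these numbers from the first flask to the last (falls, then rises / falls all the way / rises all the way / hardly changes / rises, then falls)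

I pointed out that amber and grey both had Z at 0.64 M, and that at 10.0 h amber showed D at 25.4% and grey at 15.3%. I proposed taking the chance of D as K/(K + c(L)), with the percent of D proportional to it at the charged c(L). Solving the two runs gives K = 0.912 M. This is the fork concentration, the c(L) at which an X has even chances of D and of E. It is a reading, with the scatter of two points in it.

I then applied it to north-west, where Z is the limiting reagent, with 0.640 M charged against 3.0 M of L. The chance of D at the charged c(L) is 23.3%, and the charge of Z times that chance gives 0.149 M. That is less than the 0.168 M of D that grey already held at 10.0 h, so I committed to a row that turns down before its last flask.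

The author of the forecast disagreed and put forward 0.11 M, 0.18 M, 0.24 M and 0.26 M, with the course rises all the way: “D rises but flattens as Z runs out”. For north-west, the forecast stood higher than my figure.

**Result**

The flasks gave 0.113 M, 0.155 M, 0.163 M and 0.109 M, so the course is rises, then falls, and the row turns at c(L) = 1.2 M.

    L + Z ⇌ X (K = 0.530 M⁻¹, k = 6.30 × 10⁻⁴ M⁻¹ s⁻¹)
    X ⇌ D + G (K = 0.750 M, k = 4.60 × 10⁻⁵ s⁻¹)
    L + X → E (k = 7.40 × 10⁻⁵ M⁻¹ s⁻¹)

In south-west at 15.0 h, the forward rate of X into D and G stands at 4.0 times that of L + X into E, and the rate constant of the first over that of the second, 0.622 M, divided by that flask's c(L) of 0.155 M gives the same ratio, 4.02. In north-west the same constants over c(L) = 1.85 M give a forward ratio of 0.336, the 0.109 M of D stands below the 0.149 M reckoned with the reading K = 0.912 M, and at 15.0 h that flask has Z at 0.970% of its charge, E at 34.6% and D at 3.63% of the L charged.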